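## Analysis of the target

Target 21 is a C24 norsesterterpenoid ester built from three parts. A methyl propanoate (C1, C2 and the C2 methyl) sits on C3 of a 1,2-dioxane (ring C: O1, O2, C3, C4, C5, C6). The fully substituted C6 carries a methyl group and a C7–C8 ethylene tether to C1′ of a trans-fused octahydronaphthalene. Ring A holds the gem-dimethyl carbon C5′; ring B holds the angular methyl at C8a′ and the trisubstituted alkene C2′=C3′.

There are six stereocentres in two triads four bonds apart: (2S,3S,6S) in the peroxide half and (1′R,4a′R,8a′R) in the decalin. The decalin is the mirror image of the drimane unit of the cheap plant terpenoids (sclareol, sclareolide, natural drimenol), so the usual chiral pool would give the wrong enantiomer of rings A and B.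

In the peroxide half, C2 and C3 are anti along the zigzag C1–C4. On ring C the C3 side chain and the C7 tether are cis, so in the favoured chair the side chain and the C6 methyl are equatorial and the tether is axial.

The feature that decides the strategy is the quaternary peroxide carbon C6 and its bond to C7. The two alkyl groups on C6 (CH3 and C7H2) are almost equal in size, so a ring closure that forms a C–O bond at C6 or at C3 cannot tell the two faces apart, and C1′ is too far away to help.

Sensitive groups are the O–O bond (reducing metals, organometallics, heterogeneous hydrogenation), the β-peroxy ester (base causes E1cB ring opening and C2 epimerisation), C3–H (Kornblum–DeLaMare cleavage) and the ring B alkene (ozone, singlet oxygen, peracids, strong acid). The synthesis is hard because C6 must be created in a defined relation to C3 and joined to an antipodal decalin under conditions a dialkyl peroxide survives.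

## Retrosynthetic reasoning

**21 ⇒ 20.** The C7–C8 single bond is traced back to the (E)-alkene of 20. The union step below needs an sp2 carbon at C7, and a 1,2-disubstituted alkene can be saturated by a concerted hydrogen-transfer reagent that leaves O–O bonds and the trisubstituted ring B alkene alone. The forward step adds only two hydrogens and touches no stereocentre.

**20 ⇒ 11 + 17 (key disconnection).** The C6–C7 bond, the joint between ring C and the tether, is cut. This splits the molecule into two halves of similar size, each with its own stereotriad. It also turns the quaternary centre into the cyclic tertiary peroxycarbenium ion 19, which has a single control element, the C3 side chain. A carbon nucleophile that adds along the axial trajectory ends up cis to that side chain whatever the relative size of methyl and tether. Cutting C6–O or C3–O would leave the CH3/CH2 problem unsolved. The precursor 11 has only two stereocentres, and its ketal carbon needs no control. The forward step must transfer the alkenyl group of borate 17 (through 18) to C6 of 19 faster than the cation decays.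

**11 ⇒ 10 ⇒ 8.** The ester carbon C1 is carried as the CH of a vinyl group. A carbonyl at C1 during ring closure would place the leaving group at C3 β to it and invite elimination. Oxidative cleavage and esterification restore the ester after the ring is made.

**8 ⇒ 7 ⇒ 6 ⇒ 5.** The O2–C3 bond is cut: an intramolecular SN2 displacement of a secondary sulfonate by the oxygen of a hydroperoxy ketal. This closes ring C with inversion, so C3 derives from an ordinary carbinol stereocentre. The O1–C6 bond comes from peroxyketalisation of a methyl ketone, where no stereocontrol is needed.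

**5 ⇒ 3 ⇒ 1.** The C2–C3 bond is cut. A reagent-controlled syn-crotylation of keto aldehyde 3 sets both centres in one step and delivers the vinyl group. The aldehyde reacts and the ketone is kept for the peroxide. Aldehyde 3 comes from alkene 1 by oxidative cleavage.

**17 ⇒ 16 ⇒ 15 ⇒ 14.** The C7=C8 double bond is formed by a one-carbon boryl olefination of aldehyde 15, so C7 comes from the boron reagent. The (E)-alkenylboron is reached without a strong base at the epimerisable C1′.

**14 ⇒ 13 ⇒ 12.** The bonds C4a′–C5′ and C1′–C8a′ are cut. A proton-initiated cation–olefin bicyclisation of the acyclic triene 12 closes rings A and B and sets the relative configuration of all three decalin centres. Kinetic proton loss places the alkene at C2′=C3′. The antipodal drimane series is not in the terpene pool, so the absolute configuration is taken from an enzymatic kinetic resolution of 13.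

## Alternatives that were turned down

**Alternative 1:** (the textbook route) Disconnection at O1–C6 and O2–C3. The forward sequence is a Mukaiyama–Isayama hydroperoxysilylation (Co(thd)2, O2, Et3SiH) of the 1,1-disubstituted alkene A1 to the silyl peroxide A2, then desilylation and intramolecular peroxy-Michael addition onto the (E)-2-methyl enoate. It is short, but C6 arises from a planar tertiary radical trapped by O2 with no facial bias. Even with C6 defined, the chair transition state of the Michael closure cannot distinguish CH3 from C7H2, so C3 is uncontrolled. C2 is set by an undirected enolate protonation. The target would be one of up to eight isomers that differ only in the peroxide triad and would be hard to separate. The hydrogen-atom transfer step would also attack the ring B alkene.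

**Alternative 2:** Both C–O bonds at once, by [4+2] cycloaddition of singlet oxygen to the (3E,5E)-diene A3 to give the dihydrodioxine A4, then hydrogen transfer. Suprafacial addition would fix the 3,6-cis relationship. It was turned down on three counts:
- The reactive s-cis conformer of A3 must hold the C6 methyl group inside, so the ene reaction at the trisubstituted diene terminus should outrun cycloaddition.
- The ring B alkene is itself a good ene substrate.
- Face selectivity would rest only on C2, which in A3 is α to an ester and allylic and therefore prone to epimerise or conjugate.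

**Alternative 3:** Rings A and B last: acid-induced bicyclisation of triene A5, which already carries the finished dioxane. It is attractive because farnesyl units come from the pool and two rings close in the final step. It was turned down on four counts:
- Three new stereocentres must be set against a triad four bonds away, so only a chiral acid could control them, and no highly selective chiral proton source is established for alkene-terminated cyclisations.
- The tertiary C6–O bond and the ester bind the acid.
- The position of the ring B alkene depends on an uncontrolled proton loss.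
- All this risk falls on the most advanced material, while the C6 problem still has to be solved upstream to make A5.

Key step: step 13

**Remarks on the chemistry**
- Dec stands for the (1R,4aR,8aR)-2,5,5,8a-tetramethyl-1,4,4a,5,6,7,8,8a-octahydronaphthalen-1-yl group.
- All 1,2-dioxanes keep the locants of the target: C3 bears the side chain, C6 the methyl group.
- It is assumed that the lipase acylates the (1S,4aS,8aS) antipode of 13 faster, so that 14 is recovered as the alcohol.
- The Si-face preference of the crotylborane in step 2, and the reagent antipode named in the step 5 fallback, are assigned by analogy with the allylborane of the same pinene series.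
- Compounds 1 and 12 and all reagents are taken as commercial.

## Route

Step 1
Reactants: 1 hex-5-en-2-one
Product: 3 4-oxopentanal, via ozonide 2 (not isolated)
Conditions: O3, CH2Cl2, −78 °C; then PPh3, −78 °C to rt
Reagents that add atoms: ozone, [O-][O+]=O
Why: Ozonolysis cleaves the only alkene while the methyl ketone is inert; reductive work-up gives the keto aldehyde, which is used at once because it is volatile and water-soluble.

Step 2
Reactants: 3 4-oxopentanal
Product: 5 (5R,6R)-5-hydroxy-6-methyloct-7-en-2-one, via borinate ester 4 (not isolated)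
Conditions: (Z)-but-2-ene, n-BuLi, KOtBu, THF, −78 to −45 °C; (−)-Ipc2BOMe, −78 °C; BF3·OEt2; then 3, −78 °C; then NaOH, H2O2, 0 °C to rt
Reagents that add atoms: (Z)-crotyldiisopinocampheylborane (made in the flask), C/C=C\CB([C@@H]1C[C@@H]2C[C@H]([C@H]1C)C2(C)C)[C@@H]1C[C@@H]2C[C@H]([C@H]1C)C2(C)C
Why: Brown crotylboration through a closed chair (Zimmerman–Traxler) transition state: the (Z)-crotyl unit gives the syn adduct, and the isopinocampheyl groups derived from (+)-α-pinene should direct attack to the Si face, which sets C5 and C6 as R (C3 and C2 of the target); the aldehyde reacts far faster than the methyl ketone at −78 °C.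

Step 3
Reactants: 5 (5R,6R)-5-hydroxy-6-methyloct-7-en-2-one
Product: 6 (3R,4R)-3-methyl-7-oxooct-1-en-4-yl methanesulfonate
Conditions: MsCl, Et3N, CH2Cl2, −20 to 0 °C
Reagents that add atoms: methanesulfonyl chloride, CS(Cl)(=O)=O
Why: Sulfonylation of the secondary alcohol with retention; the open hydroxy ketone should dominate over its five-membered hemiketal, and the low temperature keeps the homoallylic mesylate from eliminating.

Step 4
Reactants: 6 (3R,4R)-3-methyl-7-oxooct-1-en-4-yl methanesulfonate
Product: 7 (3R,4R)-7-hydroperoxy-7-methoxy-3-methyloct-1-en-4-yl methanesulfonate (both C7 epimers)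
Conditions: urea–H2O2, Sc(OTf)3 (cat.), MeOH, rt
Reagents that add atoms: hydrogen peroxide (as its urea adduct), OO; methanol, CO
Why: Acid-catalysed peroxyketalisation of a methyl ketone in methanol, a known entry to 3-methoxy-1,2-dioxanes; the new ketal carbon needs no control because it is ionised in step 13, and the secondary mesylate and terminal alkene should be inert under these conditions.

Step 5
Reactants: 7 (3R,4R)-7-hydroperoxy-7-methoxy-3-methyloct-1-en-4-yl methanesulfonate
Product: 8 (3S)-3-[(2R)-but-3-en-2-yl]-6-methoxy-6-methyl-1,2-dioxane (both C6 epimers)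
Conditions: KOtBu (1.1 equiv), 18-crown-6, toluene, 0 °C to rt
Reagents that add atoms: none
Why: Intramolecular version of the known alkylation of α-methoxyalkyl hydroperoxides by sulfonates: one equivalent of base gives the peroxide anion, a weak base but a strong α-effect nucleophile, which closes ring C by 6-exo-tet SN2 at C3 with inversion, so that the R carbinol carbon becomes 3S.

Step 6
Reactants: 8 (3S)-3-[(2R)-but-3-en-2-yl]-6-methoxy-6-methyl-1,2-dioxane
Product: 10 (2S)-2-[(3S)-6-methoxy-6-methyl-1,2-dioxan-3-yl]propanoic acid, via aldehyde 9 (not isolated)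
Conditions: O3, MeCN/H2O (10:1), 0 °C; then NaClO2, NaH2PO4, 2-methylbut-2-ene, 0 °C to rt
Reagents that add atoms: ozone, [O-][O+]=O; sodium chlorite, [Na+].[O-]Cl=O
Why: Ozonolysis in aqueous acetonitrile gives the aldehyde directly, and Pinnick oxidation in the same flask under phosphate buffer takes it to the acid, so the β-peroxy aldehyde 9 never meets base (no E1cB opening, no epimerisation at C2); the peroxyketal should tolerate the mildly acidic buffer.

Step 7
Reactants: 10 (2S)-2-[(3S)-6-methoxy-6-methyl-1,2-dioxan-3-yl]propanoic acid
Product: 11 methyl (2S)-2-[(3S)-6-methoxy-6-methyl-1,2-dioxan-3-yl]propanoate (both C6 epimers)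
Conditions: TMSCHN2, toluene/MeOH (4:1), 0 °C
Reagents that add atoms: trimethylsilyldiazomethane, C[Si](C)(C)C=[N+]=[N-]
Why: Methyl ester formation under neutral conditions; neither the peroxyketal nor the C2 stereocentre is exposed to acid or base.

Step 8
Reactants: 12 (2E,6E)-farnesol
Product: 13 rac-drimenol, (Dec)methanol and its mirror image
Conditions: FSO3H, i-PrNO2, −78 °C; then Et3N
Reagents that add atoms: none
Why: Superacid-induced cation–olefin bicyclisation, known for farnesol: protonation of the terminal alkene and chair–chair folding of the (E,E)-triene close rings A and B trans-fused with the CH2OH group equatorial, and kinetic loss of a proton from C3′ at low temperature should give the C2′=C3′ alkene.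

Step 9
Reactants: 13 rac-drimenol
Product: 14 (Dec)methanol, [(1R,4aR,8aR)-2,5,5,8a-tetramethyl-1,4,4a,5,6,7,8,8a-octahydronaphthalen-1-yl]methanol
Conditions: lipase from Burkholderia cepacia, vinyl acetate, t-BuOMe, rt, run past half conversion
Reagents that add atoms: none
Why: Lipase-catalysed kinetic resolution of a primary alcohol with a β-stereocentre by irreversible acylation; running past half conversion should leave the slow-reacting (1R,4aR,8aR) alcohol in high enantiomeric purity, which fixes the absolute configuration of rings A and B.

Step 10
Reactants: 14 (Dec)methanol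
Product: 15 Dec-carbaldehyde, (1R,4aR,8aR)-2,5,5,8a-tetramethyl-1,4,4a,5,6,7,8,8a-octahydronaphthalene-1-carbaldehyde
Conditions: Dess–Martin periodinane, NaHCO3, CH2Cl2, 0 °C
Reagents that add atoms: none
Why: Dess–Martin oxidation under bicarbonate buffer is fast and neutral, so the β,γ-unsaturated aldehyde should neither epimerise at C1′ nor move its double bond into conjugation; 15 is used crude at once.

Step 11
Reactants: 15 Dec-carbaldehyde
Product: 16 2-[(E)-2-(Dec)ethenyl]-4,4,5,5-tetramethyl-1,3,2-dioxaborolane
Conditions: CH2(Bpin)2, LiTMP, THF, 0 °C; then 15, −78 °C to rt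
Reagents that add atoms: bis(pinacolato)borylmethane, CC1(C)OB(CB2OC(C)(C)C(C)(C)O2)OC1(C)C
Why: Boron–Wittig olefination: the lithiated gem-diboronate adds to the aldehyde and syn B–O elimination should give the (E)-alkenylboronate; the stabilised carbanion is a weak base, which protects the C1′ stereocentre, and its carbon becomes C7.

Step 12
Reactants: 16 2-[(E)-2-(Dec)ethenyl]-4,4,5,5-tetramethyl-1,3,2-dioxaborolane
Product: 17 potassium trifluoro[(E)-2-(Dec)ethenyl]borate
Conditions: KHF2, MeOH/H2O, rt
Reagents that add atoms: potassium hydrogen difluoride, [K+].F.[F-]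
Why: Standard exchange of a pinacol boronate for the trifluoroborate salt, which is more nucleophilic at carbon and can be purified by precipitation.

Step 13
Reactants: 11 methyl (2S)-2-[(3S)-6-methoxy-6-methyl-1,2-dioxan-3-yl]propanoate; 17 potassium trifluoro[(E)-2-(Dec)ethenyl]borate
Product: 20 methyl (2S)-2-{(3S,6R)-6-[(E)-2-(Dec)ethenyl]-6-methyl-1,2-dioxan-3-yl}propanoate, via alkenyldifluoroborane 18 (not isolated), via peroxycarbenium ion 19 (not isolated)
Conditions: BF3·OEt2, 4 Å MS, MeCN/CH2Cl2, −40 to 0 °C
Reagents that add atoms: none
Why: Proposed new method: BF3·OEt2 should strip fluoride from 17 to give the alkenyldifluoroborane 18, which binds the methoxy group of 11 and releases the cyclic tertiary peroxycarbenium ion 19; ipso attack of the boron-bearing alkene carbon C7 on C6 then forms the C6–C7 bond with retention of the (E)-geometry, the closest known reaction types being the Lewis-acid-mediated allylation of 3-alkoxy-1,2-dioxanes and 1,2-dioxolanes with allylsilanes (Hosomi–Sakurai type) and the BF3-promoted addition of alkenyltrifluoroborates to acetal-derived oxocarbenium ions. No ring is closed: the step joins the two halves and creates the quaternary peroxide stereocentre C6. C6 is set by 1,4-induction from C3: in the half-chair of 19 (C5, C6, O1 and O2 coplanar) the C3 side chain sits pseudoequatorial, and attack along the axial trajectory that leads directly to a chair places the new bond cis to that side chain with the methyl group equatorial, which is (3S,6R) in 20 and (3S,6S) in 21. This control does not depend on any size difference between methyl and tether, which is why a C–C bond and not a C–O bond is formed last at C6. Both ketal epimers of 11 converge on the same cation, so their ratio does not matter. The step needs face selectivity at C6 (secured by the single ring substituent at C3), ipso regiochemistry (secured by the β-boron effect) and chemoselectivity over the ring B alkene and the O–O bond (a hindered trisubstituted alkene is a far weaker π-nucleophile than an alkenylborate, and the methoxy oxygen is the most basic site at or below 0 °C).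

Step 14
Reactants: 20 methyl (2S)-2-{(3S,6R)-6-[(E)-2-(Dec)ethenyl]-6-methyl-1,2-dioxan-3-yl}propanoate
Product: 21 methyl (2S)-2-{(3S,6S)-6-[2-(Dec)ethyl]-6-methyl-1,2-dioxan-3-yl}propanoate
Conditions: KO2CN=NCO2K, AcOH, CH2Cl2/MeOH, 0 °C to rt, repeated charges
Reagents that add atoms: none
Why: Concerted syn transfer of H2 from diimide, the standard alkene reduction that leaves O–O bonds intact; the 1,2-disubstituted alkene should react ahead of the trisubstituted ring B alkene, the mildly acidic medium avoids retro-Michael opening and C2 epimerisation, and C6 changes from R to S by CIP priority only.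

## Compound list

1 | hex-5-en-2-one | CC(=O)CCC=C | starting material
2 | 4-(1,2,4-trioxolan-3-yl)butan-2-one (ozonide) | CC(=O)CCC1OCOO1 | intermediate
3 | 4-oxopentanal | CC(=O)CCC=O | intermediate
4 | (5R,6R)-5-[(diisopinocampheylboranyl)oxy]-6-methyloct-7-en-2-one (isopinocampheyl groups from (+)-α-pinene) | CC(=O)CC[C@@H](OB([C@@H]1C[C@@H]2C[C@H]([C@H]1C)C2(C)C)[C@@H]1C[C@@H]2C[C@H]([C@H]1C)C2(C)C)[C@H](C)C=C | intermediate
5 | (5R,6R)-5-hydroxy-6-methyloct-7-en-2-one | CC(=O)CC[C@@H](O)[C@H](C)C=C | intermediate
6 | (3R,4R)-3-methyl-7-oxooct-1-en-4-yl methanesulfonate | CC(=O)CC[C@@H](OS(C)(=O)=O)[C@H](C)C=C | intermediate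
7 | (3R,4R)-7-hydroperoxy-7-methoxy-3-methyloct-1-en-4-yl methanesulfonate (C7 epimers) | COC(C)(OO)CC[C@@H](OS(C)(=O)=O)[C@H](C)C=C | intermediate
8 | (3S)-3-[(2R)-but-3-en-2-yl]-6-methoxy-6-methyl-1,2-dioxane (C6 epimers) | C=C[C@@H](C)[C@@H]1CCC(C)(OC)OO1 | intermediate
9 | (2S)-2-[(3S)-6-methoxy-6-methyl-1,2-dioxan-3-yl]propanal | O=C[C@@H](C)[C@@H]1CCC(C)(OC)OO1 | intermediate
10 | (2S)-2-[(3S)-6-methoxy-6-methyl-1,2-dioxan-3-yl]propanoic acid | OC(=O)[C@@H](C)[C@@H]1CCC(C)(OC)OO1 | intermediate
11 | methyl (2S)-2-[(3S)-6-methoxy-6-methyl-1,2-dioxan-3-yl]propanoate (C6 epimers) | COC(=O)[C@@H](C)[C@@H]1CCC(C)(OC)OO1 | intermediate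
12 | (2E,6E)-farnesol | CC(C)=CCC/C(C)=C/CC/C(C)=C/CO | starting material
13 | rac-drimenol (both enantiomers) | OC[C@@H]1C(C)=CC[C@@H]2C(C)(C)CCC[C@@]12C.OC[C@H]1C(C)=CC[C@H]2C(C)(C)CCC[C@]12C | intermediate
14 | [(1R,4aR,8aR)-2,5,5,8a-tetramethyl-1,4,4a,5,6,7,8,8a-octahydronaphthalen-1-yl]methanol, (Dec)methanol | OC[C@@H]1C(C)=CC[C@@H]2C(C)(C)CCC[C@@]12C | intermediate
15 | (1R,4aR,8aR)-2,5,5,8a-tetramethyl-1,4,4a,5,6,7,8,8a-octahydronaphthalene-1-carbaldehyde | O=C[C@@H]1C(C)=CC[C@@H]2C(C)(C)CCC[C@@]12C | intermediate
16 | 2-[(E)-2-(Dec)ethenyl]-4,4,5,5-tetramethyl-1,3,2-dioxaborolane | CC1(C)OB(/C=C/[C@@H]2C(C)=CC[C@@H]3C(C)(C)CCC[C@@]23C)OC1(C)C | intermediate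
17 | potassium trifluoro[(E)-2-(Dec)ethenyl]borate | [K+].F[B-](F)(F)/C=C/[C@@H]1C(C)=CC[C@@H]2C(C)(C)CCC[C@@]12C | intermediate
18 | difluoro[(E)-2-(Dec)ethenyl]borane | FB(F)/C=C/[C@@H]1C(C)=CC[C@@H]2C(C)(C)CCC[C@@]12C | intermediate
19 | (3S)-3-[(2S)-1-methoxy-1-oxopropan-2-yl]-6-methyl-1,2-dioxan-6-ylium (C6=O1 oxocarbenium form) | COC(=O)[C@@H](C)[C@@H]1CCC(C)=[O+]O1 | intermediate
20 | methyl (2S)-2-{(3S,6R)-6-[(E)-2-(Dec)ethenyl]-6-methyl-1,2-dioxan-3-yl}propanoate | COC(=O)[C@@H](C)[C@@H]1CC[C@](C)(/C=C/[C@@H]2C(C)=CC[C@@H]3C(C)(C)CCC[C@@]23C)OO1 | intermediate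
21 | methyl (2S)-2-{(3S,6S)-6-[2-(Dec)ethyl]-6-methyl-1,2-dioxan-3-yl}propanoate | COC(=O)[C@@H](C)[C@@H]1CC[C@](C)(CC[C@@H]2C(C)=CC[C@@H]3C(C)(C)CCC[C@@]23C)OO1 | target

## Step count and least certain steps

Total step count: 14. Longest linear sequence: 9 steps (steps 1 to 7, then 13 and 14). The decalin branch takes 7 steps (8 to 12, then 13 and 14).

**Step 13 (key step, proposed new method).** Three processes may defeat it: proton loss or fragmentation of the tertiary peroxycarbenium ion before alkenyl transfer, delivery of the alkenyl group inside the contact ion pair with loss of face selectivity, and protodeboronation of the alkenylborane.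

The fallback uses known reaction types, sets out from 11 and 14, and comes back at 20. Ester 11 is treated with propargyltrimethylsilane and SnCl4 at −78 °C. This is an SE2′ addition of the same class as the known allylsilane additions to cyclic peroxyketals, with the same axial attack. It gives the allene methyl (2S)-2-[(3S,6R)-6-methyl-6-(propa-1,2-dien-1-yl)-1,2-dioxan-3-yl]propanoate F1. Ozonolysis with PPh3 work-up turns F1 into the aldehyde methyl (2S)-2-[(3S,6R)-6-formyl-6-methyl-1,2-dioxan-3-yl]propanoate F2. In parallel, alcohol 14 undergoes a Mitsunobu reaction with 1-phenyl-1H-tetrazole-5-thiol to give the sulfide 5-{[(Dec)methyl]sulfanyl}-1-phenyl-1H-tetrazole F3. Oxidation with (NH4)6Mo7O24 and H2O2 gives the sulfone 5-{[(Dec)methyl]sulfonyl}-1-phenyl-1H-tetrazole F4. Julia–Kocienski olefination (KHMDS on F4 at −78 °C, then F2) should give 20, possibly with some (Z)-isomer methyl (2S)-2-{(3S,6R)-6-[(Z)-2-(Dec)ethenyl]-6-methyl-1,2-dioxan-3-yl}propanoate F5, which step 14 converts into the same product.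

**Step 5.** The peroxide anion may act as a base and eliminate the mesylate toward the conjugated diene (the neighbouring C–H is allylic). The ketal oxygen may also close a five-membered ether, or the hydroperoxy ketal may revert to the ketone.

The fallback changes both the leaving group and the mode of activation. It sets out from 3 and comes back at 8. (E)-Crotylboration of 3 with the reagent from (+)-Ipc2BOMe gives the anti adduct (5S,6R)-5-hydroxy-6-methyloct-7-en-2-one F6. An Appel reaction (I2, PPh3, imidazole) inverts the carbinol to the iodide (5R,6R)-5-iodo-6-methyloct-7-en-2-one F7. Peroxyketalisation as in step 4 gives (3R,4R)-7-hydroperoxy-4-iodo-7-methoxy-3-methyloct-1-ene F8. Base-free closure with Ag2O in CH2Cl2 should displace the iodide with inversion.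

**Step 14.** The alkene lies between the quaternary C6 and the tertiary C1′, so hydrogen transfer may be slow and over-reduction of the ring B alkene may compete. The fallback sets out from 20 and comes back at 21 with no new compound (F0). It replaces the stoichiometric hydrogen donor by homogeneous catalytic hydrogenation with RhCl(PPh3)3 under H2 in benzene. Its selectivity rests on the substitution pattern of the alkene, but its tolerance of the O–O bond would have to be checked.

**Step 9.** The stereocentre lies one carbon away from the reacting oxygen, so the lipase may discriminate the enantiomers poorly and leave 14 with low enantiomeric purity. The fallback sets out from 13 and comes back at 14. It separates covalent diastereomers: esterification of 13 with (S)-2-methoxy-2-phenylacetic acid (DCC, DMAP) gives [(Dec)methyl] (2S)-2-methoxy-2-phenylacetate F9 and its diastereomer from the antipodal alcohol, [(1S,4aS,8aS)-2,5,5,8a-tetramethyl-1,4,4a,5,6,7,8,8a-octahydronaphthalen-1-yl]methyl (2S)-2-methoxy-2-phenylacetate F10. The two are separated by chromatography, and F9 is cleaved with K2CO3 in MeOH.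

**Step 11.** Deprotonation of the doubly activated C1′–H of 15 (α to the aldehyde and allylic) may lead to epimerisation or double-bond migration before addition. The fallback sets out from 15 and comes back at 16. A Takai olefination (CHI3, CrCl2, THF) under non-basic conditions gives the vinyl iodide (1R,4aR,8aR)-1-[(E)-2-iodoethenyl]-2,5,5,8a-tetramethyl-1,4,4a,5,6,7,8,8a-octahydronaphthalene F11. Miyaura borylation (B2pin2, PdCl2(dppf), KOPh) then gives 16.

## Further compounds

F1 | step 13 | methyl (2S)-2-[(3S,6R)-6-methyl-6-(propa-1,2-dien-1-yl)-1,2-dioxan-3-yl]propanoate | COC(=O)[C@@H](C)[C@@H]1CC[C@](C)(C=C=C)OO1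
F2 | step 13 | methyl (2S)-2-[(3S,6R)-6-formyl-6-methyl-1,2-dioxan-3-yl]propanoate | COC(=O)[C@@H](C)[C@@H]1CC[C@](C)(C=O)OO1
F3 | step 13 | 5-{[(Dec)methyl]sulfanyl}-1-phenyl-1H-tetrazole | C(Sc1nnnn1-c1ccccc1)[C@@H]1C(C)=CC[C@@H]2C(C)(C)CCC[C@@]12C
F4 | step 13 | 5-{[(Dec)methyl]sulfonyl}-1-phenyl-1H-tetrazole | O=S(=O)(C[C@@H]1C(C)=CC[C@@H]2C(C)(C)CCC[C@@]12C)c1nnnn1-c1ccccc1
F5 | step 13 | methyl (2S)-2-{(3S,6R)-6-[(Z)-2-(Dec)ethenyl]-6-methyl-1,2-dioxan-3-yl}propanoate | COC(=O)[C@@H](C)[C@@H]1CC[C@](C)(/C=C\[C@@H]2C(C)=CC[C@@H]3C(C)(C)CCC[C@@]23C)OO1
F6 | step 5 | (5S,6R)-5-hydroxy-6-methyloct-7-en-2-one | CC(=O)CC[C@H](O)[C@H](C)C=C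
F7 | step 5 | (5R,6R)-5-iodo-6-methyloct-7-en-2-one | CC(=O)CC[C@@H](I)[C@H](C)C=C
F8 | step 5 | (3R,4R)-7-hydroperoxy-4-iodo-7-methoxy-3-methyloct-1-ene (C7 epimers) | COC(C)(OO)CC[C@@H](I)[C@H](C)C=C
F0 | step 14 | none | none
F9 | step 9 | [(Dec)methyl] (2S)-2-methoxy-2-phenylacetate | CO[C@H](C(=O)OC[C@@H]1C(C)=CC[C@@H]2C(C)(C)CCC[C@@]12C)c1ccccc1
F10 | step 9 | [(1S,4aS,8aS)-2,5,5,8a-tetramethyl-1,4,4a,5,6,7,8,8a-octahydronaphthalen-1-yl]methyl (2S)-2-methoxy-2-phenylacetate | CO[C@H](C(=O)OC[C@H]1C(C)=CC[C@H]2C(C)(C)CCC[C@]12C)c1ccccc1
F11 | step 11 | (1R,4aR,8aR)-1-[(E)-2-iodoethenyl]-2,5,5,8a-tetramethyl-1,4,4a,5,6,7,8,8a-octahydronaphthalene | I/C=C/[C@@H]1C(C)=CC[C@@H]2C(C)(C)CCC[C@@]12C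
A1 | alternative 1 | methyl (2E)-2-methyl-6-methylidene-8-(Dec)oct-2-enoate | COC(=O)/C(C)=C/CCC(=C)CC[C@@H]1C(C)=CC[C@@H]2C(C)(C)CCC[C@@]12C
A2 | alternative 1 | methyl (2E)-2,6-dimethyl-6-[(triethylsilyl)peroxy]-8-(Dec)oct-2-enoate (C6 epimers) | COC(=O)/C(C)=C/CCC(C)(OO[Si](CC)(CC)CC)CC[C@@H]1C(C)=CC[C@@H]2C(C)(C)CCC[C@@]12C
A3 | alternative 2 | methyl (2S,3E,5E)-2,6-dimethyl-8-(Dec)octa-3,5-dienoate | COC(=O)[C@@H](C)/C=C/C=C(\C)CC[C@@H]1C(C)=CC[C@@H]2C(C)(C)CCC[C@@]12C
A4 | alternative 2 | methyl (2S)-2-{(3S,6S)-6-[2-(Dec)ethyl]-6-methyl-3,6-dihydro-1,2-dioxin-3-yl}propanoate | COC(=O)[C@@H](C)[C@@H]1C=C[C@](C)(CC[C@@H]2C(C)=CC[C@@H]3C(C)(C)CCC[C@@]23C)OO1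
A5 | alternative 3 | methyl (2S)-2-{(3S,6S)-6-methyl-6-[(3E,7E)-4,8,12-trimethyltrideca-3,7,11-trien-1-yl]-1,2-dioxan-3-yl}propanoate | COC(=O)[C@@H](C)[C@@H]1CC[C@](C)(CC/C=C(\C)CC/C=C(\C)CCC=C(C)C)OO1
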